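What part of the electrophile has reacted after 30 min in north-east, with 0.600 equiv of free base, and in east, with 0.300 equiv?

all flasks: electrophile 0.050 M
- grey: nucleophile 1 equiv; free base 0.31 equiv; protic impurity 5 mM; run made earlier
- violet: nucleophile 1 equiv; free base 0.41 equiv; protic impurity 5 mM; run made earlier
- blue: nucleophile 1 equiv; free base 0.45 equiv; protic impurity 5 mM; run made earlier
- north-east: nucleophile 1.00 equiv; free base 0.600 equiv; protic impurity 5.00 mM; time 30 min
- east: nucleophile 1.00 equiv; free base 0.300 equiv; protic impurity 5.00 mM; time 30 min

- grey (time / min: electrophile / %, target / %): 2.50: 47.0, 50.6; 6.00: 40.8, 55.7; 12.0: 36.6, 55.2; 30.0: 31.3, 59.8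
- violet (time / min: electrophile / %, target / %): 4.00: 44.8, 52.2; 10.0: 37.3, 57.1; 20.0: 31.7, 58.2; 30.0: 30.1, 60.0
- blue (time / min: electrophile / %, target / %): 8.00: 39.7, 53.1; 15.0: 36.4, 58.4; 25.0: 32.9, 60.2; 30.0: 30.3, 59.7

(each reading ± 1 percentage point)



* part of the electrophile that has reacted at the end, north-east
* part of the electrophile that has reacted at the end, east
* what raising the equivalents of free base from its lowest to its highest value here does to the part of the electrophile that has reacted (changes below 5 percentage points count as none) (it rises / no change / it falls)

The grey curve falls steeply at the start: by 2.50 min it has lost 53.0% of the electrophile. In grey, target, at 50.6%, already stands above electrophile, at 47.0%, so the crossing in that run lies before its first reading. Then comes the knee: in the violet run the last 10.0 min take just 1.6 percentage points of electrophile. At 30 min target reads 59.8% on average over the three runs, with free base from 0.31 equiv to 0.45 equiv.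

Electrophile and target do not add up to the whole. The gap reads 2.40% in grey at 2.50 min, but at 30 min it reads 8.90% in grey, 9.90% in violet and 10.0% in blue. I read it as electrophile lost to the protic impurity, one for one, which makes the impurity, charged at 5.00 mM against 0.050 M of electrophile, the limiting reagent of that loss. The gap then has a loss ceiling: 10.0%, the protic impurity charged over the electrophile charged.

My reckoning adds the target level and the ceiling, giving 69.8% for both flasks, though holding the target level at 0.600 equiv is a guess.

The forecast prints 70% for north-east (range 66% to 77%), 69.5% for east (range 67% to 72%), and no change, on this ground: “Rate and extent look zero order in base here.”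

The flask gives 70.4% in north-east and 68.1% in east, a change of 2.3 points, so the trend is no change.

    electrophile + nucleophile ⇌ acid set free + target (K = 18.0, k = 0.400 M⁻¹ s⁻¹)
    nucleophile + acid set free ⇌ protonated nucleophile, settled at all times (K = 4700 M⁻¹)
    acid set free + free base ⇌ salt of the base (K = 13000 M⁻¹, k = 0.0360 M⁻¹ s⁻¹)
    electrophile + protic impurity → quenched substrate (k = 0.0660 M⁻¹ s⁻¹)

East at 30.0 min holds target 59.2% and quenched substrate 8.97%, which stays under the loss ceiling of 10.0%, with protic impurity 10.3% of its charge left. The forecast's trend fails at a later time: at 300 min north-east stands at 87.5% and east at 77.7%, which is 9.8 points apart, more than the margin of 5 points.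

In the neighbour flask, east with 0.020 M of protic impurity, the ceiling is 40.0%, so I expect a reacted part above that of east. It reaches 86.8%, with target 56.4%, quenched substrate 30.4% under that ceiling, and protic impurity 24% of its charge left.

(The readings were generated by integration for an exercise; the scatter is artificial.)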